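**Plan**

- Locants (stilbene-trimer numbering, units a, b, c): C7 is the O-bearing benzylic carbon, C8 its neighbour, C9–C14 the resorcinol ring of each unit (ring B = C9b–C14b, ring C = C9c–C14c).
- Cuts: C7c–C10b (seven-membered ring), C8b–C9b (union of the two halves), C8a–C9a (3,5-dihydroxyphenyl group), C8c–C9c (side chain on ring C). Each dihydrofuran is then taken back to a six-membered ring by putting a carbonyl carbon back between C8b and C10c (and between C8a and C12b), which gives a 2-arylchroman-4-one.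
- Enabling feature: O11c, ring C, C7b and its 4-hydroxyphenyl group are O1, the fused benzene ring, C2 and the 2-aryl group of (2S)-naringenin. In such a chroman-4-one the electron-rich ring carbon C4a (→ C10c) can shift from C4 to C3 (→ C8b); the pyranone shrinks to the furan and C4 is left outside as an ester, later exchanged for ring B. The same holds for ring B and unit a.
- Forward: naringenin → 5-triflate → ring contraction (furan of unit b on ring C) → ketone side chain at C9c → acid; naringenin → 7-triflate → same contraction (furan of unit a on ring B) → aryl group at C8a; decarboxylative union C8b–C9b; cationic closure of the seven-membered ring; demethylation.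
- Stereochemistry: C7a and C7b are C2 of (2S)-naringenin and are never touched. C8a and C8b are set trans to them when the carboxyl groups are exchanged for aryl groups. C7c is set in the ring closure by the rigid fused tetracycle.

Key step: step 3

Assumption: (2S)-naringenin of high enantiomeric purity is taken as a commercial flavanone; no step before the ring contractions uses a base strong enough to open it to the chalcone.

**Step 1**
Reactants: 1 (2S)-naringenin; 2 trimethylsilyldiazomethane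
Product: 3 (2S)-5-hydroxy-7-methoxy-2-(4-methoxyphenyl)chroman-4-one
Conditions: TMSCHN2 (3 equiv), MeOH/PhMe, 0 °C → rt
Reagents that add atoms: trimethylsilyldiazomethane, C[Si](C)(C)C=[N+]=[N-]
Why: Diazoalkane O-methylation of the two free acidic phenols (O7–H, O4'–H) should leave the hydrogen-bonded O5–H alone, and without base the flavanone should not open to the chalcone, so C2 stays S.

**Step 2**
Reactants: 3 (2S)-5-hydroxy-7-methoxy-2-(4-methoxyphenyl)chroman-4-one; 4 trifluoromethanesulfonic anhydride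
Product: 5 (2S)-7-methoxy-2-(4-methoxyphenyl)-4-oxochroman-5-yl trifluoromethanesulfonate
Conditions: Tf2O (1.3 equiv), pyridine, CH2Cl2, −20 → 0 °C
Reagents that add atoms: trifluoromethanesulfonic anhydride, O=S(=O)(OS(=O)(=O)C(F)(F)F)C(F)(F)F
Why: O-Sulfonylation of the chelated phenol with a strong electrophile and a weak base turns O5 into the leaving group for the later C9c–C8c bond and makes the fused ring stable to the oxidant of step 3.

**Step 3**
Reactants: 5 (2S)-7-methoxy-2-(4-methoxyphenyl)-4-oxochroman-5-yl trifluoromethanesulfonate; 6 trimethyl orthoformate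
Product: 8 methyl (2S,3S)-6-methoxy-2-(4-methoxyphenyl)-4-[(trifluoromethanesulfonyl)oxy]-2,3-dihydro-1-benzofuran-3-carboxylate, via enol ether 7 (not isolated)
Conditions: PhI(OAc)2 (1.2 equiv), H2SO4 (0.5 equiv), HC(OMe)3, 0 °C → rt; aq. NaHCO3
Reagents that add atoms: trimethyl orthoformate, COC(OC)OC; water, O
Why: Acid and HC(OMe)3 turn the ketone into enol ether 7, PhI(OAc)2 puts its trivalent iodine on C3 anti to the C2 aryl group and methanol re-adds at C4; the ring carbon C4a then shifts from C4 to C3 with loss of iodobenzene, and the dimethoxycarbenium ion left at C4 ends as the methyl ester on aqueous work-up. The closest known reaction type is the hypervalent-iodine (or thallium trinitrate) oxidative 1,2-aryl rearrangement of flavanones and alkyl aryl ketones to arylacetic esters. The five-membered ring is not closed end-on: it arises by this 1,2-shift through a bridged phenonium-type transition state, the six-membered ring O1–C2–C3–C4–C4a–C8a losing C4. C2 is untouched and stays S; the new centre C3 is set by inversion (C4a enters anti to the equatorial C–I bond), which places the ester trans to the C2 aryl group. The step needs migration of the fused ring carbon and not of the 4-methoxyphenyl group (isoflavone path) or loss of HI (flavone path); the ketal at C4 stabilises the cation left behind, the migrating carbon has a para methoxy group and an ortho ring oxygen, and only the C4–C4a bond is antiperiplanar to the equatorial C–I bond.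

**Step 4**
Reactants: 8 methyl (2S,3S)-6-methoxy-2-(4-methoxyphenyl)-4-[(trifluoromethanesulfonyl)oxy]-2,3-dihydro-1-benzofuran-3-carboxylate; 9 2',4'-dimethoxyacetophenone
Product: 10 methyl (2S,3S)-4-[2-(2,4-dimethoxyphenyl)-2-oxoethyl]-6-methoxy-2-(4-methoxyphenyl)-2,3-dihydro-1-benzofuran-3-carboxylate
Conditions: 9 (2.5 equiv), Pd(OAc)2 (5 mol %), XPhos (10 mol %), K3PO4 (2.5 equiv), PhMe, 80 °C
Reagents that add atoms: 2',4'-dimethoxyacetophenone, CC(=O)c1ccc(OC)cc1OC
Why: Palladium-catalysed ketone α-arylation of the methyl ketone enolate with the aryl triflate should form C9c–C8c; K3PO4 spares the ester, C8b can only return to the more stable trans ester, and ring opening by β-elimination is disfavoured because the C7b–O bond lies orthogonal to the enolate π system.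

**Step 5**
Reactants: 10 methyl (2S,3S)-4-[2-(2,4-dimethoxyphenyl)-2-oxoethyl]-6-methoxy-2-(4-methoxyphenyl)-2,3-dihydro-1-benzofuran-3-carboxylate; 11 trimethyltin hydroxide
Product: 12 (2S,3S)-4-[2-(2,4-dimethoxyphenyl)-2-oxoethyl]-6-methoxy-2-(4-methoxyphenyl)-2,3-dihydro-1-benzofuran-3-carboxylic acid
Conditions: Me3SnOH (6 equiv), ClCH2CH2Cl, 80 °C; then 1 M HCl
Reagents that add atoms: trimethyltin hydroxide, C[Sn](C)(C)O
Why: Trimethyltin hydroxide ester cleavage (neutral acyl–oxygen cleavage) should free the hindered acid without touching the ketone or the dihydrofuran.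

**Step 6**
Reactants: 1 (2S)-naringenin; 13 N-phenylbis(trifluoromethanesulfonimide)
Product: 14 (2S)-5-hydroxy-2-(4-hydroxyphenyl)-4-oxochroman-7-yl trifluoromethanesulfonate
Conditions: PhNTf2 (1.05 equiv), i-Pr2NEt (1.1 equiv), THF, 0 °C
Reagents that add atoms: N-phenylbis(trifluoromethanesulfonimide), O=S(=O)(N(c1ccccc1)S(=O)(=O)C(F)(F)F)C(F)(F)F
Why: Chemoselective O-sulfonylation of the most acidic phenol (O7–H, vinylogous to the C4 carbonyl) with one equivalent of a mild triflating agent; O4'–H is less acidic and O5–H is chelated.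

**Step 7**
Reactants: 14 (2S)-5-hydroxy-2-(4-hydroxyphenyl)-4-oxochroman-7-yl trifluoromethanesulfonate; 2 trimethylsilyldiazomethane
Product: 15 (2S)-5-methoxy-2-(4-methoxyphenyl)-4-oxochroman-7-yl trifluoromethanesulfonate
Conditions: TMSCHN2 (excess, in portions), 48% aq. HBF4 (cat.), CH2Cl2/MeOH, 0 °C → rt
Reagents that add atoms: trimethylsilyldiazomethane, C[Si](C)(C)C=[N+]=[N-]
Why: Acid-catalysed diazoalkane O-methylation (methyldiazonium as the alkylating agent) should reach the chelated O5–H as well as O4'–H, and the base-free medium again keeps C2 from epimerising through the chalcone.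

**Step 8**
Reactants: 15 (2S)-5-methoxy-2-(4-methoxyphenyl)-4-oxochroman-7-yl trifluoromethanesulfonate; 6 trimethyl orthoformate
Product: 17 methyl (2S,3S)-4-methoxy-2-(4-methoxyphenyl)-6-[(trifluoromethanesulfonyl)oxy]-2,3-dihydro-1-benzofuran-3-carboxylate, via enol ether 16 (not isolated)
Conditions: PhI(OAc)2 (1.2 equiv), H2SO4 (0.5 equiv), HC(OMe)3, 0 °C → rt; aq. NaHCO3
Reagents that add atoms: trimethyl orthoformate, COC(OC)OC; water, O
Why: The same oxidative 1,2-aryl shift ring contraction as in step 3, on the flavanone whose fused ring becomes ring B; C2 (→ C7a) stays S and the ester at C3 (→ C8a) should come out trans by the same anti addition and inversion.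

**Step 9**
Reactants: 17 methyl (2S,3S)-4-methoxy-2-(4-methoxyphenyl)-6-[(trifluoromethanesulfonyl)oxy]-2,3-dihydro-1-benzofuran-3-carboxylate; 11 trimethyltin hydroxide
Product: 18 (2S,3S)-4-methoxy-2-(4-methoxyphenyl)-6-[(trifluoromethanesulfonyl)oxy]-2,3-dihydro-1-benzofuran-3-carboxylic acid
Conditions: Me3SnOH (6 equiv), ClCH2CH2Cl, 80 °C; then 1 M HCl
Reagents that add atoms: trimethyltin hydroxide, C[Sn](C)(C)O
Why: Trimethyltin hydroxide ester cleavage is chosen because it should leave the aryl triflate intact, which aqueous hydroxide would not.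

**Step 10**
Reactants: 18 (2S,3S)-4-methoxy-2-(4-methoxyphenyl)-6-[(trifluoromethanesulfonyl)oxy]-2,3-dihydro-1-benzofuran-3-carboxylic acid; 19 1-iodo-3,5-dimethoxybenzene
Product: 20 (2S,3S)-3-(3,5-dimethoxyphenyl)-4-methoxy-2-(4-methoxyphenyl)-2,3-dihydro-1-benzofuran-6-yl trifluoromethanesulfonate
Conditions: 19 (3 equiv), Ir[dF(CF3)ppy]2(dtbbpy)PF6 (2 mol %), NiCl2·glyme (10 mol %), dtbbpy (15 mol %), Cs2CO3 (1.5 equiv), DMF, 450 nm LEDs, rt
Reagents that add atoms: 1-iodo-3,5-dimethoxybenzene, COc1cc(I)cc(OC)c1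
Why: Nickel/photoredox decarboxylative arylation: the excited iridium complex oxidises the carboxylate, CO2 is lost, and the benzylic C8a radical is taken up by the arylnickel species from the iodide (which adds to nickel far faster than the triflate); the C8a–aryl bond should form on the face away from the C7a aryl group (2,3-trans).

**Step 11**
Reactants: 12 (2S,3S)-4-[2-(2,4-dimethoxyphenyl)-2-oxoethyl]-6-methoxy-2-(4-methoxyphenyl)-2,3-dihydro-1-benzofuran-3-carboxylic acid; 20 (2S,3S)-3-(3,5-dimethoxyphenyl)-4-methoxy-2-(4-methoxyphenyl)-2,3-dihydro-1-benzofuran-6-yl trifluoromethanesulfonate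
Product: 21 1-(2,4-dimethoxyphenyl)-2-{(2S,3S)-3-[(2S,3S)-3-(3,5-dimethoxyphenyl)-4-methoxy-2-(4-methoxyphenyl)-2,3-dihydro-1-benzofuran-6-yl]-6-methoxy-2-(4-methoxyphenyl)-2,3-dihydro-1-benzofuran-4-yl}ethan-1-one
Conditions: 12 (1.3 equiv), Cs2CO3 (0.65 equiv), Ir[dF(CF3)ppy]2(dtbbpy)PF6 (2 mol %), NiCl2·glyme (10 mol %), dtbbpy (15 mol %), DMF, 450 nm LEDs, 30 °C
Reagents that add atoms: none
Why: The same nickel/photoredox decarboxylative arylation joins the halves at C8b–C9b; aryl triflates are competent electrophiles for nickel–bipyridine in such alkyl–aryl couplings, the aryl group should be delivered trans to the C7b aryl group, and only one equivalent of base per acid is used so that the ketone CH2 is not enolised.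

**Step 12**
Reactants: 21 the ketone of step 11
Product: 23 octa-O-methyl ether of the target, via benzylic alcohol 22 (not isolated)
Conditions: NaBH4 (2 equiv), THF/MeOH, 0 °C → rt; AcOH quench, concentrate; then TFA (10 equiv), CH2Cl2 (0.005 M), −20 → 0 °C
Reagents that add atoms: none
Why: Hydride reduction gives alcohol 22 (both epimers), which in acid loses water to the 2,4-dimethoxybenzylic cation at C7c, and intramolecular Friedel–Crafts alkylation closes the seven-membered ring, the known acid cyclisation of stilbene dihydrobenzofurans of the ε-viniferin type; attack is expected at C10b, next to the tied-back furan oxygen, and not at C14b, which is shielded by the O13b methyl group, and under these reversible conditions the C7c aryl group should end pseudo-axial and syn to H8b (7cS), because an equatorial aryl group would clash with O11b in the plane of ring B.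

**Step 13**
Reactants: 23 octa-O-methyl ether of the target
Product: 24 CNP0154774.1 (target)
Conditions: BBr3 (20 equiv), CH2Cl2, −78 °C → rt; then MeOH, H2O
Reagents that add atoms: none
Why: Lewis-acid cleavage of all eight aryl methyl ethers; no C–H stereocentre is acidic, and ionisation of a C7–O bond can only re-close to the same trans dihydrofuran.

**Compound list**

1 | (2S)-naringenin, (2S)-5,7-dihydroxy-2-(4-hydroxyphenyl)chroman-4-one | O=C1C[C@@H](c2ccc(O)cc2)Oc2cc(O)cc(O)c21 | starting material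
2 | trimethylsilyldiazomethane | C[Si](C)(C)C=[N+]=[N-] | starting material
3 | (2S)-5-hydroxy-7-methoxy-2-(4-methoxyphenyl)chroman-4-one | O=C1C[C@@H](c2ccc(OC)cc2)Oc2cc(OC)cc(O)c21 | intermediate
4 | trifluoromethanesulfonic anhydride | O=S(=O)(OS(=O)(=O)C(F)(F)F)C(F)(F)F | starting material
5 | (2S)-7-methoxy-2-(4-methoxyphenyl)-4-oxochroman-5-yl trifluoromethanesulfonate | O=C1C[C@@H](c2ccc(OC)cc2)Oc2cc(OC)cc(OS(=O)(=O)C(F)(F)F)c21 | intermediate
6 | trimethyl orthoformate | COC(OC)OC | starting material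
7 | (2S)-4,7-dimethoxy-2-(4-methoxyphenyl)-2H-chromen-5-yl trifluoromethanesulfonate (enol ether, formed in situ) | COC1=C[C@@H](c2ccc(OC)cc2)Oc2cc(OC)cc(OS(=O)(=O)C(F)(F)F)c21 | intermediate
8 | methyl (2S,3S)-6-methoxy-2-(4-methoxyphenyl)-4-[(trifluoromethanesulfonyl)oxy]-2,3-dihydro-1-benzofuran-3-carboxylate | COC(=O)[C@H]1c2c(OS(=O)(=O)C(F)(F)F)cc(OC)cc2O[C@@H]1c1ccc(OC)cc1 | intermediate
9 | 2',4'-dimethoxyacetophenone | CC(=O)c1ccc(OC)cc1OC | starting material
10 | methyl (2S,3S)-4-[2-(2,4-dimethoxyphenyl)-2-oxoethyl]-6-methoxy-2-(4-methoxyphenyl)-2,3-dihydro-1-benzofuran-3-carboxylate | COC(=O)[C@H]1c2c(CC(=O)c3ccc(OC)cc3OC)cc(OC)cc2O[C@@H]1c1ccc(OC)cc1 | intermediate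
11 | trimethyltin hydroxide | C[Sn](C)(C)O | starting material
12 | (2S,3S)-4-[2-(2,4-dimethoxyphenyl)-2-oxoethyl]-6-methoxy-2-(4-methoxyphenyl)-2,3-dihydro-1-benzofuran-3-carboxylic acid | OC(=O)[C@H]1c2c(CC(=O)c3ccc(OC)cc3OC)cc(OC)cc2O[C@@H]1c1ccc(OC)cc1 | intermediate
13 | N-phenylbis(trifluoromethanesulfonimide) | O=S(=O)(N(c1ccccc1)S(=O)(=O)C(F)(F)F)C(F)(F)F | starting material
14 | (2S)-5-hydroxy-2-(4-hydroxyphenyl)-4-oxochroman-7-yl trifluoromethanesulfonate | O=C1C[C@@H](c2ccc(O)cc2)Oc2cc(OS(=O)(=O)C(F)(F)F)cc(O)c21 | intermediate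
15 | (2S)-5-methoxy-2-(4-methoxyphenyl)-4-oxochroman-7-yl trifluoromethanesulfonate | O=C1C[C@@H](c2ccc(OC)cc2)Oc2cc(OS(=O)(=O)C(F)(F)F)cc(OC)c21 | intermediate
16 | (2S)-4,5-dimethoxy-2-(4-methoxyphenyl)-2H-chromen-7-yl trifluoromethanesulfonate (enol ether, formed in situ) | COC1=C[C@@H](c2ccc(OC)cc2)Oc2cc(OS(=O)(=O)C(F)(F)F)cc(OC)c21 | intermediate
17 | methyl (2S,3S)-4-methoxy-2-(4-methoxyphenyl)-6-[(trifluoromethanesulfonyl)oxy]-2,3-dihydro-1-benzofuran-3-carboxylate | COc1ccc([C@H]2Oc3cc(OS(=O)(=O)C(F)(F)F)cc(OC)c3[C@@H]2C(=O)OC)cc1 | intermediate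
18 | (2S,3S)-4-methoxy-2-(4-methoxyphenyl)-6-[(trifluoromethanesulfonyl)oxy]-2,3-dihydro-1-benzofuran-3-carboxylic acid | COc1ccc([C@H]2Oc3cc(OS(=O)(=O)C(F)(F)F)cc(OC)c3[C@@H]2C(=O)O)cc1 | intermediate
19 | 1-iodo-3,5-dimethoxybenzene | COc1cc(I)cc(OC)c1 | starting material
20 | (2S,3S)-3-(3,5-dimethoxyphenyl)-4-methoxy-2-(4-methoxyphenyl)-2,3-dihydro-1-benzofuran-6-yl trifluoromethanesulfonate | COc1ccc([C@H]2Oc3cc(OS(=O)(=O)C(F)(F)F)cc(OC)c3[C@@H]2c2cc(OC)cc(OC)c2)cc1 | intermediate
21 | 1-(2,4-dimethoxyphenyl)-2-{(2S,3S)-3-[(2S,3S)-3-(3,5-dimethoxyphenyl)-4-methoxy-2-(4-methoxyphenyl)-2,3-dihydro-1-benzofuran-6-yl]-6-methoxy-2-(4-methoxyphenyl)-2,3-dihydro-1-benzofuran-4-yl}ethan-1-one | COc1ccc([C@H]2Oc3cc(cc(OC)c3[C@@H]2c2cc(OC)cc(OC)c2)[C@H]2c3c(CC(=O)c4ccc(OC)cc4OC)cc(OC)cc3O[C@@H]2c2ccc(OC)cc2)cc1 | intermediate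
22 | secondary alcohol from ketone 21 (both epimers at the carbinol carbon, formed in situ) | COc1ccc([C@H]2Oc3cc(cc(OC)c3[C@@H]2c2cc(OC)cc(OC)c2)[C@H]2c3c(CC(O)c4ccc(OC)cc4OC)cc(OC)cc3O[C@@H]2c2ccc(OC)cc2)cc1 | intermediate
23 | octa-O-methyl ether of the target (7aS,8aS,7bS,8bS,7cS) | COc1ccc([C@H]2Oc3c4c(cc(OC)c3[C@@H]2c2cc(OC)cc(OC)c2)[C@H]2c3c(cc(OC)cc3O[C@@H]2c2ccc(OC)cc2)C[C@H]4c2ccc(OC)cc2OC)cc1 | intermediate
24 | CNP0154774.1 (7aS,8aS,7bS,8bS,7cS) | Oc1ccc([C@H]2Oc3c4c(cc(O)c3[C@@H]2c2cc(O)cc(O)c2)[C@H]2c3c(cc(O)cc3O[C@@H]2c2ccc(O)cc2)C[C@H]4c2ccc(O)cc2O)cc1 | target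

**Step count and risks**

Total step count: 13. Longest linear sequence: 8 steps (steps 1–5 then 11–13, or steps 6–13).

Steps most likely to fail:

Step 11. The hindered secondary benzylic C8b radical may be reduced or dimerise before the arylnickel species captures it, and the triflate may add to nickel too slowly. The fallback sets out from 12 and 20 and returns at 21. It replaces the light-driven coupling with an aryl electrophile by a thermal nickel coupling of a redox-active ester with an aryl boron nucleophile. Acid 12 is condensed with N-hydroxytetrachlorophthalimide (diisopropylcarbodiimide, CH2Cl2) to the 4,5,6,7-tetrachloro-1,3-dioxoisoindolin-2-yl ester of 12 F1. Triflate 20 is borylated (B2pin2, Pd(dppf)Cl2, KOAc, dioxane, 80 °C) to the pinacol boronate of 20 F2, which is cleaved (NaIO4, NH4OAc, acetone/water) to the boronic acid of 20 F3. F1 and F3 are then joined with NiCl2·6H2O, 4,7-diphenyl-1,10-phenanthroline and Et3N in dioxane/DMF at 75 °C to give 21.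

Step 3. The 4-methoxyphenyl group may migrate from C2 to C3 (isoflavone), HI may be lost to the flavone, or ketal formation next to the triflate may be too slow. The fallback sets out from 5 and returns at 8. It separates the two tasks of the oxidant: the leaving group is installed first, and the same C4a shift is then triggered by a Lewis acid (the α-halo ketal 1,2-aryl rearrangement). Ketone 5 is brominated at C3 (PhNMe3Br3, THF, rt) to the 2,3-trans bromide (2R,3R)-3-bromo-7-methoxy-2-(4-methoxyphenyl)-4-oxochroman-5-yl trifluoromethanesulfonate F4. This is ketalised (HC(OMe)3, MeOH, TsOH) to (2R,3R)-3-bromo-4,4,7-trimethoxy-2-(4-methoxyphenyl)chroman-5-yl trifluoromethanesulfonate F5. ZnBr2 in toluene at 90 °C should then induce the ring contraction with inversion at C3 and loss of methyl bromide, giving 8.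

Step 12. The C7c cation may attack the other free ortho carbon of ring B (C14b) and give the regioisomeric tetracycle. The fallback sets out from 14 and returns at 24. It blocks C14b sterically with a bulky silyl ether on the neighbouring oxygen O13b in place of the methyl ether. Triflate 14 is methylated only at O4' (TMSCHN2, MeOH, no acid) to (2S)-5-hydroxy-2-(4-methoxyphenyl)-4-oxochroman-7-yl trifluoromethanesulfonate F6, and this is silylated (i-Pr3SiOTf, 2,6-lutidine, CH2Cl2) to (2S)-2-(4-methoxyphenyl)-4-oxo-5-[tri(propan-2-yl)silyloxy]chroman-7-yl trifluoromethanesulfonate F7. The conditions of step 8 then lead through the enol ether (2S)-4-methoxy-2-(4-methoxyphenyl)-5-[tri(propan-2-yl)silyloxy]-2H-chromen-7-yl trifluoromethanesulfonate F8 to methyl (2S,3S)-2-(4-methoxyphenyl)-6-[(trifluoromethanesulfonyl)oxy]-4-[tri(propan-2-yl)silyloxy]-2,3-dihydro-1-benzofuran-3-carboxylate F9. The conditions of step 9 give the corresponding carboxylic acid F10, and those of step 10 give (2S,3S)-3-(3,5-dimethoxyphenyl)-2-(4-methoxyphenyl)-4-[tri(propan-2-yl)silyloxy]-2,3-dihydro-1-benzofuran-6-yl trifluoromethanesulfonate F11. Union with 12 under the conditions of step 11 gives the O13b-silyl analogue of ketone 21 F12. Reduction gives the O13b-silyl analogue of alcohol 22 F13, and acid closure gives the O13b-silyl hepta-O-methyl ether of the target F14. BBr3 should then remove the silyl and methyl groups together to give 24.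

**Further compounds**

F1 | step 11 | 4,5,6,7-tetrachloro-1,3-dioxoisoindolin-2-yl ester of acid 12 | O=C(ON1C(=O)c2c(Cl)c(Cl)c(Cl)c(Cl)c2C1=O)[C@H]1c2c(CC(=O)c3ccc(OC)cc3OC)cc(OC)cc2O[C@@H]1c1ccc(OC)cc1
F2 | step 11 | 2-[(2S,3S)-3-(3,5-dimethoxyphenyl)-4-methoxy-2-(4-methoxyphenyl)-2,3-dihydro-1-benzofuran-6-yl]-4,4,5,5-tetramethyl-1,3,2-dioxaborolane | COc1ccc([C@H]2Oc3cc(B4OC(C)(C)C(C)(C)O4)cc(OC)c3[C@@H]2c2cc(OC)cc(OC)c2)cc1
F3 | step 11 | [(2S,3S)-3-(3,5-dimethoxyphenyl)-4-methoxy-2-(4-methoxyphenyl)-2,3-dihydro-1-benzofuran-6-yl]boronic acid | COc1ccc([C@H]2Oc3cc(B(O)O)cc(OC)c3[C@@H]2c2cc(OC)cc(OC)c2)cc1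
F4 | step 3 | (2R,3R)-3-bromo-7-methoxy-2-(4-methoxyphenyl)-4-oxochroman-5-yl trifluoromethanesulfonate (2,3-trans) | O=C1[C@H](Br)[C@@H](c2ccc(OC)cc2)Oc2cc(OC)cc(OS(=O)(=O)C(F)(F)F)c21
F5 | step 3 | (2R,3R)-3-bromo-4,4,7-trimethoxy-2-(4-methoxyphenyl)chroman-5-yl trifluoromethanesulfonate | COC1(OC)[C@H](Br)[C@@H](c2ccc(OC)cc2)Oc2cc(OC)cc(OS(=O)(=O)C(F)(F)F)c21
F6 | step 12 | (2S)-5-hydroxy-2-(4-methoxyphenyl)-4-oxochroman-7-yl trifluoromethanesulfonate | O=C1C[C@@H](c2ccc(OC)cc2)Oc2cc(OS(=O)(=O)C(F)(F)F)cc(O)c21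
F7 | step 12 | (2S)-2-(4-methoxyphenyl)-4-oxo-5-[tri(propan-2-yl)silyloxy]chroman-7-yl trifluoromethanesulfonate | O=C1C[C@@H](c2ccc(OC)cc2)Oc2cc(OS(=O)(=O)C(F)(F)F)cc(O[Si](C(C)C)(C(C)C)C(C)C)c21
F8 | step 12 | (2S)-4-methoxy-2-(4-methoxyphenyl)-5-[tri(propan-2-yl)silyloxy]-2H-chromen-7-yl trifluoromethanesulfonate | COC1=C[C@@H](c2ccc(OC)cc2)Oc2cc(OS(=O)(=O)C(F)(F)F)cc(O[Si](C(C)C)(C(C)C)C(C)C)c21
F9 | step 12 | methyl (2S,3S)-2-(4-methoxyphenyl)-6-[(trifluoromethanesulfonyl)oxy]-4-[tri(propan-2-yl)silyloxy]-2,3-dihydro-1-benzofuran-3-carboxylate | COc1ccc([C@H]2Oc3cc(OS(=O)(=O)C(F)(F)F)cc(O[Si](C(C)C)(C(C)C)C(C)C)c3[C@@H]2C(=O)OC)cc1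
F10 | step 12 | (2S,3S)-2-(4-methoxyphenyl)-6-[(trifluoromethanesulfonyl)oxy]-4-[tri(propan-2-yl)silyloxy]-2,3-dihydro-1-benzofuran-3-carboxylic acid | COc1ccc([C@H]2Oc3cc(OS(=O)(=O)C(F)(F)F)cc(O[Si](C(C)C)(C(C)C)C(C)C)c3[C@@H]2C(=O)O)cc1
F11 | step 12 | (2S,3S)-3-(3,5-dimethoxyphenyl)-2-(4-methoxyphenyl)-4-[tri(propan-2-yl)silyloxy]-2,3-dihydro-1-benzofuran-6-yl trifluoromethanesulfonate | COc1ccc([C@H]2Oc3cc(OS(=O)(=O)C(F)(F)F)cc(O[Si](C(C)C)(C(C)C)C(C)C)c3[C@@H]2c2cc(OC)cc(OC)c2)cc1
F12 | step 12 | O13b-tri(propan-2-yl)silyl analogue of ketone 21 | COc1ccc([C@H]2Oc3cc(cc(O[Si](C(C)C)(C(C)C)C(C)C)c3[C@@H]2c2cc(OC)cc(OC)c2)[C@H]2c3c(CC(=O)c4ccc(OC)cc4OC)cc(OC)cc3O[C@@H]2c2ccc(OC)cc2)cc1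
F13 | step 12 | O13b-tri(propan-2-yl)silyl analogue of alcohol 22 (both carbinol epimers) | COc1ccc([C@H]2Oc3cc(cc(O[Si](C(C)C)(C(C)C)C(C)C)c3[C@@H]2c2cc(OC)cc(OC)c2)[C@H]2c3c(CC(O)c4ccc(OC)cc4OC)cc(OC)cc3O[C@@H]2c2ccc(OC)cc2)cc1
F14 | step 12 | O13b-tri(propan-2-yl)silyl hepta-O-methyl ether of the target | COc1ccc([C@H]2Oc3c4c(cc(O[Si](C(C)C)(C(C)C)C(C)C)c3[C@@H]2c2cc(OC)cc(OC)c2)[C@H]2c3c(cc(OC)cc3O[C@@H]2c2ccc(OC)cc2)C[C@H]4c2ccc(OC)cc2OC)cc1
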